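The data come from a simulation with made-up constants, noise included.

The pitfall is to give Q one rate constant for the whole run: these runs change pace early, and you can read that off them.

common to all: Z 40 mM

| flask | Q | X | L | remark | time |
|---|---|---|---|---|---|
| blue | 0.10 M | 0.10 M | 0.30 M | run made earlier |  |
| amber | 0.15 M | 0.15 M | 0.30 M | run made earlier |  |
| ochre | 0.20 M | 0.20 M | 0.60 M | run made earlier |  |
| alder | 0.20 M | 0.20 M | 0.300 M |  | 4.0 d |
| birch | 0.20 M | 0.20 M | 0.300 M |  | 8.0 d |

| run | time / d | X / % | Q / % | J / % |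
|---|---|---|---|---|
| blue | 0.625 | 48.8 | 8.4 | 22.2 |
| blue | 1.25 | 47.8 | 5.3 | 24.1 |
| blue | 2.08 | 47.5 | 2.7 | 25.5 |
| blue | 2.50 | 46.6 | 2.1 | 25.7 |
| blue | 3.00 | 46.8 | 2.2 | 26.7 |
| blue | 4.00 | 46.7 | 0.8 | 26.7 |
| amber | 0.625 | 48.7 | 11.0 | 22.2 |
| amber | 1.25 | 48.5 | 6.5 | 22.8 |
| amber | 2.08 | 47.8 | 3.0 | 24.9 |
| amber | 2.50 | 47.5 | 1.4 | 24.9 |
| amber | 3.00 | 48.5 | 1.4 | 25.3 |
| amber | 4.00 | 46.1 | 1.7 | 26.6 |
| ochre | 0.333 | 49.4 | 8.0 | 28.0 |
| ochre | 0.625 | 46.9 | 2.2 | 26.4 |
| ochre | 1.04 | 47.4 | 1.3 | 26.1 |
| ochre | 2.00 | 45.6 | 0 | 26.5 |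
| ochre | 4.00 | 44.1 | 0 | 28.1 |

(standard deviation of a reading: 0.5 percentage points)

- E is single-handed; Q and X are mirror images of each other, charged as a racemate, each of them at the stated concentration
- an excess is the difference of the two amounts in percent of their sum
- an excess is below zero if the other one leads

- the winner by excess of X over Q among what is left of the two; "neither" if no more than 2 percentage points parts them (alder / birch / neither)
- excess of X over Q among what is left of the two at the end, alder
- excess of X over Q among what is left of the two at the end, birch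

Read the last row of blue: X stands at 46.7 % while Q is down to 0.8 %. So suppose each Q lost takes one L. Then L minus Q stays at the spare L, the charge of L less the charge of Q. Near the end Q falls pseudo-first-order against it.

Divide the rise of ln(L/Q) since the start by the spare L. That gives a clock of the catalyst's work, and flasks with the same Z should share it.

Take the rows at 0.625 d. Blue reads 7.29 /M, amber 6.80 /M and ochre 6.85 /M, though their spare L differs.

Now the last rows, at 4.00 d. Blue reads 18.7 /M and amber 18.1 /M; these small Q readings carry much of the scatter. Their mean, 18.4 /M, is what I carry: the catalyst clock.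

The clock ran at 11.2 /M/d at first, then at 3.39 /M/d. I take the early fall in pace as over and let that later pace run on, which gives 32.0 /M for birch.

Alder and birch have 0.100 M spare, so I reckon Q at 0.0118 M for alder and 0.00280 M for birch. The selectivity factor read from blue's last row is roughly 60.6. With it my excesses are 88.3 % for alder and 97.0 % for birch.

The forecast gave 88 % and 96 %, “so birch leads”, and on birch it stands below mine.

The flasks give 89.2 % for alder and 96.9 % for birch, so the winner is birch.

    L + E + Q → E + J (k = 0.00954 /M²/s)
    L + E + X → E + D (k = 1.62 × 10⁻⁴ /M²/s)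
    J ⇌ D (k = 4.51 × 10⁻⁵ /s)
    2 E ⇌ G (K = 1020 /M, k = 0.00155 /M/s)
    Z → E (k = 7.29 × 10⁻⁵ /s)

In alder the half-life of Q by its own step is 0.24 d at 0.230 d, but at 4.0 d, with L at 34 % of its charge and E at 10.5 % of the catalyst charged, it is 1.98 d, far longer. Birch's further days at that slow pace take Q from 2.73 % to 0.742 %. Carry the clock 18.4 /M to the neighbour flask, alder with 0.75 M of L: its spare L of 0.550 M leaves 0.00293 % of the charged Q, and that flask holds 0 %.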